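**Plan**
- Numbering: chain C1 (benzylic) to C20 with the ketone at C5; ring C1' (chain), C2' (H), C3' and C4' (oxygen). Retrosynthetically, the catechol and the ketone are masked as two methyl ethers and a dioxolane, then the C1'–C1 bond is cut, then the C5–C6 bond.
- The C1'–C1 cut rests on the ring pattern: chain at C1', hydrogen at C2' and oxygen at C3'/C4' is what remains when a carbon nucleophile adds to 3,4-dimethoxybenzyne (triple bond C1'≡C2') meta to the flanking C3' methoxy group and C2' is then protonated.
- Forward: a pentadecyl Grignard reagent is acylated by a 5-bromopentanoyl unit (C5–C6), the ketone is ketalised and the bromide is exchanged for iodide.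
- The iodide is turned into the primary alkyllithium, which adds to the aryne released from a lithiated chlorodimethoxybenzene (C1'–C1); acid hydrolysis and BBr3 demethylation then give the target.
- No ring is closed and the target has no stereocentre, so no stereocontrol is needed.

Key step: step 4

**Step 1**
Reactants: 1 1-bromopentadecane; 2 5-bromopentanoyl chloride
Product: 4 1-bromoicosan-5-one, via pentadecylmagnesium bromide 3 (not isolated)
Conditions: Mg, THF, 45 °C; then added to 2 (1.1 equiv), Fe(acac)3 (3 mol%), THF, −78 °C
Reagents that add atoms: none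
Why: Iron-catalysed acylation of a Grignard reagent by an acid chloride is far faster at low temperature than attack of the organomagnesium on the new ketone or on either primary C–Br bond, so the coupling should stop at the bromo ketone.

**Step 2**
Reactants: 4 1-bromoicosan-5-one; 5 ethane-1,2-diol
Product: 6 2-(4-bromobutyl)-2-pentadecyl-1,3-dioxolane
Conditions: p-TsOH·H2O (cat.), toluene, reflux, Dean–Stark trap
Reagents that add atoms: none
Why: Acid-catalysed ketalisation with azeotropic removal of water (dioxolane formation) should proceed cleanly because the primary bromide is inert to the acid and the diol.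

**Step 3**
Reactants: 6 2-(4-bromobutyl)-2-pentadecyl-1,3-dioxolane
Product: 7 2-(4-iodobutyl)-2-pentadecyl-1,3-dioxolane
Conditions: NaI (3 equiv), NaHCO3 (cat.), acetone, reflux
Reagents that add atoms: sodium iodide, [Na+].[I-]
Why: Finkelstein exchange (SN2 at the primary carbon) is driven by precipitation of NaBr from acetone, and NaHCO3 keeps the medium neutral so the dioxolane survives.

**Step 4**
Reactants: 7 2-(4-iodobutyl)-2-pentadecyl-1,3-dioxolane; 8 4-chloro-1,2-dimethoxybenzene
Product: 13 2-[4-(3,4-dimethoxyphenyl)butyl]-2-pentadecyl-1,3-dioxolane, via 2-(4-lithiobutyl)-2-pentadecyl-1,3-dioxolane 9 (not isolated), via (6-chloro-2,3-dimethoxyphenyl)lithium 10 (not isolated), via 3,4-dimethoxybenzyne 11 (not isolated), via aryllithium adduct 12 (not isolated)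
Conditions: 7, t-BuLi (2.05 equiv), Et2O/pentane, −78 °C; separately 8 (1.2 equiv), s-BuLi (1.2 equiv), THF, −95 °C; solutions combined at −95 °C, warmed to −20 °C; then H2O
Reagents that add atoms: none
Why: Iodine–lithium exchange with two equivalents of t-BuLi gives the primary alkyllithium 9, while s-BuLi removes the ring hydrogen of 8 flanked by chlorine and methoxy (directed ortho-lithiation) to give 10, which loses LiCl on warming and releases aryne 11 with its triple bond between C1' and C2'. Organolithium 9 adds to C1' (aryne carbolithiation, the known addition of alkyllithiums to 3-methoxybenzynes made by ortho-lithiation and halide loss from haloanisoles), forming the C1'–C1 bond and leaving aryllithium 12, which water protonates at C2'. The step needs attack at C1' and not at C2'; the C3' methoxy group beside the triple bond withdraws electron density through the sigma frame, so the negative charge develops at C2' next to the C–O bond and the nucleophile enters meta to that oxygen. Should some lithiation occur at C6' instead, the resulting 4,5-dimethoxybenzyne is symmetrical and gives the same product. A butyllithium is chosen as the sacrificial base because its conjugate acid, butane, cannot protonate 9, whereas the secondary amine left by a lithium amide could. No ring is closed and no stereocentre is created, and the dioxolane keeps C5 inert towards all organolithiums present.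

**Step 5**
Reactants: 13 2-[4-(3,4-dimethoxyphenyl)butyl]-2-pentadecyl-1,3-dioxolane
Product: 14 1-(3,4-dimethoxyphenyl)icosan-5-one
Conditions: 2 M aq. HCl, THF, 40 °C
Reagents that add atoms: water, O
Why: Acid-catalysed hydrolysis of the dioxolane (ketal deprotection) regenerates the C5 ketone, while the aryl methyl ethers are stable to dilute aqueous acid.

**Step 6**
Reactants: 14 1-(3,4-dimethoxyphenyl)icosan-5-one
Product: 15 1-(3,4-dihydroxyphenyl)icosan-5-one
Conditions: BBr3 (4 equiv), CH2Cl2, −78 → 0 °C, argon; then H2O, 0 °C
Reagents that add atoms: none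
Why: BBr3-mediated cleavage of aryl methyl ethers (Lewis-acid complexation, then bromide attack on the methyl groups) frees the catechol, and the ketone, only reversibly complexed at low temperature, is returned on aqueous work-up.

**Compound list**
1 | 1-bromopentadecane | CCCCCCCCCCCCCCCBr | starting material
2 | 5-bromopentanoyl chloride | O=C(Cl)CCCCBr | starting material
3 | pentadecylmagnesium bromide | CCCCCCCCCCCCCCC[Mg]Br | intermediate
4 | 1-bromoicosan-5-one | CCCCCCCCCCCCCCCC(=O)CCCCBr | intermediate
5 | ethane-1,2-diol | OCCO | starting material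
6 | 2-(4-bromobutyl)-2-pentadecyl-1,3-dioxolane | BrCCCCC1(CCCCCCCCCCCCCCC)OCCO1 | intermediate
7 | 2-(4-iodobutyl)-2-pentadecyl-1,3-dioxolane | ICCCCC1(CCCCCCCCCCCCCCC)OCCO1 | intermediate
8 | 4-chloro-1,2-dimethoxybenzene | COc1ccc(Cl)cc1OC | starting material
9 | 2-(4-lithiobutyl)-2-pentadecyl-1,3-dioxolane | [Li]CCCCC1(CCCCCCCCCCCCCCC)OCCO1 | intermediate
10 | (6-chloro-2,3-dimethoxyphenyl)lithium | COc1ccc(Cl)c([Li])c1OC | intermediate
11 | 3,4-dimethoxybenzyne (1,2-didehydro-3,4-dimethoxybenzene) | COC1=C(OC)C#CC=C1 | intermediate
12 | {2,3-dimethoxy-6-[4-(2-pentadecyl-1,3-dioxolan-2-yl)butyl]phenyl}lithium | COc1ccc(CCCCC2(CCCCCCCCCCCCCCC)OCCO2)c([Li])c1OC | intermediate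
13 | 2-[4-(3,4-dimethoxyphenyl)butyl]-2-pentadecyl-1,3-dioxolane | COc1ccc(CCCCC2(CCCCCCCCCCCCCCC)OCCO2)cc1OC | intermediate
14 | 1-(3,4-dimethoxyphenyl)icosan-5-one | CCCCCCCCCCCCCCCC(=O)CCCCc1ccc(OC)c(OC)c1 | intermediate
15 | 1-(3,4-dihydroxyphenyl)icosan-5-one | CCCCCCCCCCCCCCCC(=O)CCCCc1ccc(O)c(O)c1 | target

**Summary**
Total step count: 6. Longest linear sequence: 6 steps (1 to 15).

**Steps most likely to fail**

Step 4. The chain organolithium may lose the race for the aryne to the chloroaryllithium or to the product aryllithium (biaryl formation), or it may be protonated before the aryne is released. The fallback forms the same C1'–C1 bond by cross-coupling and sets out from 7. Zinc insertion (Zn dust, LiCl, THF, 40 °C) should give [4-(2-pentadecyl-1,3-dioxolan-2-yl)butyl]zinc iodide F1. Negishi coupling of this reagent with commercial 4-bromo-1,2-dimethoxybenzene (Pd(OAc)2, SPhos, THF, 25–50 °C) should deliver 13, where the route resumes.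

Step 1. The Grignard reagent may add a second time to the ketone, or iron-mediated coupling or reduction may occur at a C–Br bond. The fallback sets out from 2, which is treated with N,O-dimethylhydroxylamine hydrochloride and pyridine (CH2Cl2, 0 °C) to give the Weinreb amide 5-bromo-N-methoxy-N-methylpentanamide F2. Uncatalysed addition of Grignard reagent 3 (from 1) in THF at 0 °C, followed by dilute HCl work-up, should give 4 by way of the chelated tetrahedral intermediate, which cannot over-add. The route is rejoined at 4.

Step 6. Cleavage of the second methyl ether may stall, the Lewis acid may promote enolisation and self-condensation at C5, and the catechol may oxidise in air during a long work-up. The fallback changes the phenol protection and sets out from 7.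
- Commercial 4-chlorobenzene-1,2-diol is converted with chloro(methoxy)methane and i-Pr2NEt (CH2Cl2, 0 °C) into 4-chloro-1,2-bis(methoxymethoxy)benzene F3.
- Lithiation with s-BuLi (THF, −95 °C) should give [6-chloro-2,3-bis(methoxymethoxy)phenyl]lithium F4.
- On warming in the presence of 9 (made from 7 as in step 4), F4 should release 3,4-bis(methoxymethoxy)benzyne F5.
- Addition of 9 should give {2,3-bis(methoxymethoxy)-6-[4-(2-pentadecyl-1,3-dioxolan-2-yl)butyl]phenyl}lithium F6, and protonation should give 2-{4-[3,4-bis(methoxymethoxy)phenyl]butyl}-2-pentadecyl-1,3-dioxolane F7.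
- HCl in MeOH/THF/H2O at 50 °C should then remove both acetal ethers and the dioxolane in one operation, returning to the route at 15 without any Lewis acid.

**Further compounds**
F1 | step 4 | [4-(2-pentadecyl-1,3-dioxolan-2-yl)butyl]zinc iodide | I[Zn]CCCCC1(CCCCCCCCCCCCCCC)OCCO1
F2 | step 1 | 5-bromo-N-methoxy-N-methylpentanamide | CON(C)C(=O)CCCCBr
F3 | step 6 | 4-chloro-1,2-bis(methoxymethoxy)benzene | COCOc1ccc(Cl)cc1OCOC
F4 | step 6 | [6-chloro-2,3-bis(methoxymethoxy)phenyl]lithium | COCOc1ccc(Cl)c([Li])c1OCOC
F5 | step 6 | 3,4-bis(methoxymethoxy)benzyne | COCOC1=C(OCOC)C#CC=C1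
F6 | step 6 | {2,3-bis(methoxymethoxy)-6-[4-(2-pentadecyl-1,3-dioxolan-2-yl)butyl]phenyl}lithium | COCOc1ccc(CCCCC2(CCCCCCCCCCCCCCC)OCCO2)c([Li])c1OCOC
F7 | step 6 | 2-{4-[3,4-bis(methoxymethoxy)phenyl]butyl}-2-pentadecyl-1,3-dioxolane | COCOc1ccc(CCCCC2(CCCCCCCCCCCCCCC)OCCO2)cc1OCOC
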